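The unbranched C36 acyl chain offers no handle beyond C1, so four adjacent methylenes, C15–C18, are carried as the ring carbons C2–C5 of a 2,5-disubstituted thiophene and unveiled later by Raney Ni. Everything rests on the C14–C15 disconnection: a Friedel–Crafts acylation joins the free alpha carbon of 2-octadecylthiophene (C15–C36) to the acid chloride of monomethyl tetradecanedioate (C1–C14) in one operation, giving a UV-active, chromatographable keto ester that already contains all 36 chain carbons. Deoxygenation of the ketone, desulfurisation and enzyme-controlled acyl transfer to the primary hydroxyl of tyrosol, whose para-substituted benzene ring and phenol remain untouched, complete the synthesis.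

Key step: step 3

Assumption: monomethyl tetradecanedioate (14-methoxy-14-oxotetradecanoic acid) is taken to be purchasable as such; the fragment count 14 + 4 + 18 reproduces the hexatriacontanoyl chain of the target, which has no stereocentre.

Step 1
Reactants: 1 thiophene; 2 1-bromooctadecane
Product: 4 2-octadecylthiophene, via 2-thienyllithium 3 (not isolated)
Conditions: n-BuLi (1.1 equiv), thiophene (1.3 equiv), THF, −78 → 0 °C; then 2 (1.0 equiv), 0 °C → reflux
Reagents that add atoms: none
Why: Sulfur-directed deprotonation of thiophene at C2 by n-BuLi followed by SN2 alkylation of the 2-thienyllithium with the primary bromide (lithiation–alkylation) should give the monoalkyl heterocycle, and the excess of volatile thiophene ensures that no long-chain bromide is left to contaminate the product.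

Step 2
Reactants: 5 14-methoxy-14-oxotetradecanoic acid (monomethyl tetradecanedioate)
Product: 6 methyl 14-chloro-14-oxotetradecanoate
Conditions: (COCl)2 (1.5 equiv), DMF (cat.), CH2Cl2, 0 °C → rt; concentrate and use crude
Reagents that add atoms: oxalyl chloride, ClC(=O)C(=O)Cl
Why: Catalytic DMF forms the chloroiminium species that converts the carboxylic acid into the acid chloride with only gaseous by-products, while the methyl ester at the other terminus is inert (acid chloride formation).

Step 3
Reactants: 4 2-octadecylthiophene; 6 methyl 14-chloro-14-oxotetradecanoate
Product: 7 methyl 14-(5-octadecylthiophen-2-yl)-14-oxotetradecanoate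
Conditions: SnCl4 (1.3 equiv), CH2Cl2, 0 °C → rt; then ice-cold dilute HCl
Reagents that add atoms: none
Why: SnCl4 ionises acid chloride 6 to an acylium ion (or its tight complex), which attacks C5 of 4 to give a sulfur-stabilised sigma complex that loses a proton, restoring the aromatic ring and forming the C14–C15 bond of the future chain. The closest known reaction type is the Friedel–Crafts acylation of 2-alkylthiophenes with half-ester acid chlorides of diacids, a standard entry to long-chain acids. No ring is closed and no stereocentre is created. The selectivity required is positional (alpha against beta attack on the heterocycle) together with mono-acylation: thiophene reacts far faster at an alpha carbon, the only other alpha carbon already bears the octadecyl group, and the new acyl group deactivates the ring towards a second attack. SnCl4 is chosen because it is mild enough not to oligomerise the electron-rich alkylthiophene, and the methyl ester is not an acyl donor under these conditions. The product should hold all 36 chain carbons (14 + 4 + 18) in a keto ester that is far easier to purify than the waxes on either side of it.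

Step 4
Reactants: 7 methyl 14-(5-octadecylthiophen-2-yl)-14-oxotetradecanoate
Product: 9 methyl 14-(5-octadecylthiophen-2-yl)tetradecanoate, via racemic carbinol 8 (not isolated)
Conditions: Et3SiH (3 equiv), CF3CO2H–CH2Cl2, rt
Reagents that add atoms: none
Why: Ionic hydrogenation of an aryl ketone, in which protonation and hydride transfer from Et3SiH give the carbinol (formed racemic and then erased), which ionises to a thienyl-stabilised cation and accepts a second hydride; the methyl ester is inert, and any ring-reduced thiolane would be desulfurised to the same product in step 5.

Step 5
Reactants: 9 methyl 14-(5-octadecylthiophen-2-yl)tetradecanoate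
Product: 10 methyl hexatriacontanoate
Conditions: Raney Ni (W-2, large excess), H2 (1 atm), THF–MeOH, reflux; hot filtration
Reagents that add atoms: none
Why: Raney Ni hydrogenolyses both C–S bonds and saturates the liberated four-carbon unit (reductive desulfurisation), so that the ring carbons become C15–C18 of the unbranched chain, while methanol as co-solvent makes any ester exchange on the basic metal surface degenerate.

Step 6
Reactants: 10 methyl hexatriacontanoate; 11 tyrosol (2-(4-hydroxyphenyl)ethanol)
Product: 12 2-(4-hydroxyphenyl)ethyl hexatriacontanoate (target)
Conditions: Novozym 435 (immobilised Candida antarctica lipase B), 11 (3 equiv), toluene–2-methylbutan-2-ol, 5 Å molecular sieves, 70 °C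
Reagents that add atoms: none
Why: Lipase-catalysed transesterification, in which the serine acyl-enzyme formed from the methyl ester is intercepted by primary aliphatic alcohols but not by phenols, so tyrosol should be acylated only at its CH2OH group while the sieves remove methanol and the tertiary alcohol co-solvent is not a substrate.

Compound list
1 | thiophene | c1ccsc1 | starting material
2 | 1-bromooctadecane | CCCCCCCCCCCCCCCCCCBr | starting material
3 | 2-thienyllithium (not isolated) | [Li]c1cccs1 | intermediate
4 | 2-octadecylthiophene | CCCCCCCCCCCCCCCCCCc1cccs1 | intermediate
5 | 14-methoxy-14-oxotetradecanoic acid (monomethyl tetradecanedioate) | COC(=O)CCCCCCCCCCCCC(=O)O | starting material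
6 | methyl 14-chloro-14-oxotetradecanoate | COC(=O)CCCCCCCCCCCCC(=O)Cl | intermediate
7 | methyl 14-(5-octadecylthiophen-2-yl)-14-oxotetradecanoate | CCCCCCCCCCCCCCCCCCc1ccc(s1)C(=O)CCCCCCCCCCCCC(=O)OC | intermediate
8 | methyl 14-hydroxy-14-(5-octadecylthiophen-2-yl)tetradecanoate (racemic, not isolated) | CCCCCCCCCCCCCCCCCCc1ccc(s1)C(O)CCCCCCCCCCCCC(=O)OC | intermediate
9 | methyl 14-(5-octadecylthiophen-2-yl)tetradecanoate | CCCCCCCCCCCCCCCCCCc1ccc(s1)CCCCCCCCCCCCCC(=O)OC | intermediate
10 | methyl hexatriacontanoate | CCCCCCCCCCCCCCCCCCCCCCCCCCCCCCCCCCCC(=O)OC | intermediate
11 | tyrosol, 2-(4-hydroxyphenyl)ethanol | OCCc1ccc(O)cc1 | starting material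
12 | 2-(4-hydroxyphenyl)ethyl hexatriacontanoate | CCCCCCCCCCCCCCCCCCCCCCCCCCCCCCCCCCCC(=O)OCCc1ccc(O)cc1 | target

Total step count: 6. Longest linear sequence: 5 steps (steps 1, 3, 4, 5, 6; step 2 feeds the convergent key step).

Steps most likely to fail

Step 3 (key acylation). The risks are Lewis-acid-induced oligomerisation of the electron-rich alkylthiophene, stalling of the reaction because SnCl4 is tied up by the ester and ketone carbonyls, and partial attack at a beta position. The fallback reverses the polarity at the same bond. 2-Octadecylthiophene 4 would be deprotonated at its only free alpha position with n-BuLi in THF at 0 °C to give (5-octadecylthiophen-2-yl)lithium F1. Transmetalation with ZnCl2 would give chloro(5-octadecylthiophen-2-yl)zinc F2, which would be coupled with acid chloride 6 under Pd(PPh3)4 catalysis in THF at room temperature (Negishi-type acylation). The organozinc should not add to the methyl ester or to the product ketone, and the site of lithiation fixes the regiochemistry. The fallback sets out from 4 (with 6) and comes back to the route at 7.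

Step 6 (enzymatic acyl transfer). The risks are slow or incomplete acyl transfer because the C36 chain is poorly accommodated in the acyl channel of the enzyme, failure of the waxy ester and the polar tyrosol to share one solvent phase, and hydrolysis of the acyl-enzyme by adventitious water. The fallback replaces acyl transfer by alkylation of the carboxylate. Methyl ester 10 would be saponified (KOH, EtOH–toluene, reflux; then HCl) to hexatriacontanoic acid F3. This acid would be esterified with tyrosol 11 under Mitsunobu conditions (PPh3, diisopropyl azodicarboxylate, THF, 45 °C). Only the aliphatic hydroxyl can be turned into an oxyphosphonium leaving group, and the carboxylic acid, far more acidic than the phenol, acts as the nucleophile, so the phenol should stay free. The fallback sets out from 10 and comes back at 12.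

Step 4 (ketone to methylene). The risks are arrest at the carbinol or its trifluoroacetate, acid-induced dimerisation through the thienyl cation, and partial ionic hydrogenation of the ring that complicates purification. The fallback is a thioketal desulfurisation (Mozingo-type reduction). Ketone 7 would be condensed with ethane-1,2-dithiol under BF3·OEt2 in CH2Cl2 to give methyl 13-[2-(5-octadecylthiophen-2-yl)-1,3-dithiolan-2-yl]tridecanoate F4. The Raney Ni treatment of step 5, with a larger excess of Raney Ni, would then remove the dithiolane and the ring sulfur in one operation. The fallback sets out from 7 and comes back at 10, bypassing 9.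

Further compounds
F1 | step 3 | (5-octadecylthiophen-2-yl)lithium | [Li]c1ccc(CCCCCCCCCCCCCCCCCC)s1
F2 | step 3 | chloro(5-octadecylthiophen-2-yl)zinc | Cl[Zn]c1ccc(CCCCCCCCCCCCCCCCCC)s1
F3 | step 6 | hexatriacontanoic acid | CCCCCCCCCCCCCCCCCCCCCCCCCCCCCCCCCCCC(=O)O
F4 | step 4 | methyl 13-[2-(5-octadecylthiophen-2-yl)-1,3-dithiolan-2-yl]tridecanoate | CCCCCCCCCCCCCCCCCCc1ccc(s1)C2(SCCS2)CCCCCCCCCCCCC(=O)OC
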